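The chair opened on a racemate with reagent dosed over 2.5 d and a precatalyst loading between those of two earlier runs.

| setting | north | north-west | flask |
|---|---|---|---|
| left-handed substrate | 0.012 M | 0.012 M | 0.012 M |
| right-handed substrate | 0.012 M | 0.012 M | 0.012 M |
| reagent | 2.5 equiv (fed, over 2.5 d) | 2.5 equiv (fed, over 2.5 d) | 2.50 equiv (fed, over 2.5 d) |
| precatalyst | 0.1 mol% | 0.4 mol% | 0.2 mol% |
| impurity | 5.8 µM | 5.8 µM | 5.8 µM |
| remark | run made earlier; the fed solution adds 1.0 times the starting volume | run made earlier; the fed solution adds 1.0 times the starting volume | the fed solution adds 1.0 times the starting volume |
| time |  |  | 5.0 d |

| run | time / d | left-handed substrate / % | right-handed substrate / % |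
|---|---|---|---|
| north | 0.417 | 50.6 | 49.8 |
| north | 1.25 | 45.1 | 46.7 |
| north | 2.50 | 37.7 | 41.5 |
| north | 4.00 | 31.8 | 34.7 |
| north | 5.00 | 28.3 | 29.9 |
| north-west | 1.04 | 47.5 | 48.1 |
| north-west | 2.08 | 42.5 | 44.3 |
| north-west | 3.00 | 36.7 | 38.1 |
| north-west | 4.00 | 32.8 | 34.3 |
| north-west | 5.00 | 26.9 | 29.2 |

(scatter of a reading: 1 percentage point)

- part of the left-handed substrate and right-handed substrate charged together that has reacted at 5.0 d
- excess of left-handed product over right-handed product in the product at 5.0 d
- excess of right-handed substrate over left-handed substrate among what is left of the two at 5.0 d

- reagent is single-handed; left-handed substrate and right-handed substrate are mirror images of each other, charged as a racemate, each of them at the stated concentration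
- amounts are per litre of the starting volume; all of the dose is in the solution fed
- an excess is the difference of the two amounts in percent of their sum
- an excess is below zero if the other one leads
- the handed part of reagent does not stay in what it makes, so the products of the two hands are mirror images too

The kineticist reported that the north run had reacted 41.8% at 5.0 d and the north-west run 43.9%, a gap comparable to the scatter, on a factor 4.00 in precatalyst. She proposed to replace the changing c(reagent) by its mean, which makes the loss of the two substrates together pseudo-first-order. The number to carry would be the mean loss constant λ, the logarithm of charged over remaining substrate divided by the time, which from both runs is 0.112 /d. She tested the error of the mean: at 2.50 d in the north run, λ gives 24.4% reacted, more than the 20.8% read, so the mean runs ahead at that reading. She committed to 42.9% reacted in the flask at 5.0 d, and added that, with the other charges and the dosing time held, λ should follow the reagent charge while the share of reagent left stays similar, but that it says nothing about the hands.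

The forecaster then gave c 43%, eP 6% and eS 4.5%, the two excesses on the ground that “left-handed substrate goes slightly faster”.

The flask gives c 41.2%, eS 1.94% and eP 32.7%, which is 27 percentage points above the forecast.

    racemization catalyst + impurity → spent catalyst (k = 16000 /M/min)
    left-handed substrate + racemization catalyst ⇌ right-handed substrate + racemization catalyst, rate k2*[racemization catalyst]*[left-handed substrate] forward; the back reaction follows from the equilibrium constant (k = 77.8 /M/min)
    reagent + left-handed substrate → left-handed product (k = 0.0103 /M/min)
    reagent + right-handed substrate → right-handed product (k = 0.00506 /M/min)
    precatalyst → racemization catalyst (k = 0.00706 /min)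

In the flask at 2.55 d, the forward racemization of left-handed substrate has a first-order constant of 1.02 /d, about ten times λ, and reagent uses left-handed substrate at 0.18 of the forward racemization rate. At that moment reagent is used 2.0 times as fast on left-handed substrate as on right-handed substrate, and at 5.00 d the flask holds 27.3% left-handed product and 13.9% right-handed product, beside 28.8% left-handed substrate and 30.0% right-handed substrate. Scaled to the 6.20 equiv of reagent in a neighbour flask, otherwise charged like the flask, λ becomes 0.278 /d and gives 75.1% reacted at 5.0 d; that neighbour stands at 74.5% reacted, with eP 30.6%.

(All runs are simulated with made-up constants; scatter was added.)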